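**Plan**

1. Retrosynthesis: remove the three angelates one at a time (C11, then C9, then C15). Derive the C4 ketone and C5=C6 conjugation from a C4 alcohol with a C6 exocyclic methylene. Then cut C1–C11 (seven-membered ring) as the acylation of a lactone enolate in which C15 is tied to O9 as a temporary lactone.
2. Next cut C2–C1 (olefination of a cyclobutanone) and the cyclobutane bonds C2–C3 and C7–C8 (intramolecular vinylketene–alkene [2+2]). The open chain comes from a C5 enal acetal by two aldol reactions (C9–C10 and C4–C5).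
3. Forward ring order: cyclobutane and six-membered ring together, then the temporary lactone bridge, then the seven-membered carbocycle, last the enone.
4. Stereochemistry: C9 and C4 by reagent-controlled aldols. C4 in the tether steers the [2+2] (C3, C7, C8; the E-alkene puts the C8 methyl syn to the C4–C6 bridge). C2 by hydride from the face away from the C9 chain, C1 by the lactone tether from C9, C11 by hydride on the cage ketone. C4 is then erased by oxidation.
5. Enabling feature: C2 and C8 are the 1,3-carbons of the cyclobutane and carry C1 and C9 pseudo-axially on the same face, so C1 and C9 face each other. Since C15 and O9 are cis in the target, a two-atom O9–C15 bridge fits and leaves C11 only one face of C1.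

Key step: step 14

Locants used in the text (target numbering): C1 = quaternary carbon bearing CH3 and C15H2O; C2, C3, C8, C7 = cyclobutane (C2 bonded to C1, C3 the bridgehead next to C4=O, C7 the bridgehead next to C6, C8 quaternary with CH3); C4(=O)–C5=C6(CH3) = enone bridge; C9(O)–C10H2–C11(O) = chain from C8 back to C1. Locants inside compound names are those of the name.

Assumption: (R)-HYTRA and the (S,S)-bisphosphoramide are taken to show the sense of induction known for simple aldehydes; if the sense were opposite, the antipodal reagent would be used.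

**Step 1**
Reactants: 1 (E)-4,4-dimethoxy-2-methylbut-2-enal; 2 (R)-2-hydroxy-1,2,2-triphenylethyl acetate [(R)-HYTRA]
Product: 3 (R)-2-hydroxy-1,2,2-triphenylethyl (3R,4E)-3-hydroxy-6,6-dimethoxy-4-methylhex-4-enoate
Conditions: LiN(i-Pr)2 (2.2 equiv), THF, −78 to 0 °C; MgBr2; then 1, THF/2-methylbutane, −115 °C; aq. NH4Cl
Reagents that add atoms: none
Why: Auxiliary-controlled acetate aldol addition in which the magnesium enolate of the doubly deprotonated chiral acetate adds 1,2 to the enal under basic conditions that leave the dimethyl acetal intact, the triphenylglycol unit being expected to set C9 as (R).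

**Step 2**
Reactants: 3
Product: 4 (3R,4E)-3-hydroxy-N,6,6-trimethoxy-N,4-dimethylhex-4-enamide
Conditions: MeNH(OMe)·HCl, i-PrMgCl, THF, −20 to 0 °C
Reagents that add atoms: N,O-dimethylhydroxylamine hydrochloride, CNOC.Cl
Why: Ester aminolysis by the chloromagnesium amide of N,O-dimethylhydroxylamine gives the N-methoxy-N-methylamide, which should resist the later base, hydride and Lewis acid steps and accept a carbon nucleophile only once, and it frees the auxiliary diol for recovery.

**Step 3**
Reactants: 4
Product: 5 (3R,4E)-N,6,6-trimethoxy-N,4-dimethyl-3-(triethylsilyloxy)hex-4-enamide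
Conditions: Et3SiCl, imidazole, CH2Cl2, 0 °C
Reagents that add atoms: chlorotriethylsilane, CC[Si](Cl)(CC)CC
Why: Standard silyl ether formation at the only hydroxyl group, with triethylsilyl chosen so that it can later be removed in the presence of a tert-butyldimethylsilyl ether.

**Step 4**
Reactants: 5
Product: 6 (3R,4E)-N-methoxy-N,4-dimethyl-6-oxo-3-(triethylsilyloxy)hex-4-enamide
Conditions: LiBF4, MeCN/H2O (98:2), rt
Reagents that add atoms: water, O
Why: Mild Lewis acid-assisted hydrolysis of the allylic dimethyl acetal should give the conjugated E-enal without loss of the acid-sensitive triethylsilyl ether.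

**Step 5**
Reactants: 7 methyl 3-methylbut-2-enoate
Product: 8 tert-butyl[(1-methoxy-3-methylbuta-1,3-dien-1-yl)oxy]dimethylsilane
Conditions: LiN(i-Pr)2, THF/DMPU, −78 °C; t-BuMe2SiCl
Reagents that add atoms: tert-butyldimethylsilyl chloride, CC(C)(C)[Si](C)(C)Cl
Why: Kinetic γ-deprotonation of the senecioate and O-silylation of the dienolate is the standard preparation of the silyl dienol ether needed for a vinylogous Mukaiyama aldol reaction.

**Step 6**
Reactants: 6; 8
Product: 9 methyl (2E,5S,6E,8R)-5-hydroxy-10-[methoxy(methyl)amino]-3,7-dimethyl-10-oxo-8-(triethylsilyloxy)deca-2,6-dienoate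
Conditions: SiCl4, (S,S)-binaphthyl-2,2'-diamine-derived bisphosphoramide (5 mol%), i-Pr2NEt (cat.), CH2Cl2, −78 °C; aq. NaHCO3
Reagents that add atoms: none
Why: Lewis base-activated SiCl4 promotes a vinylogous Mukaiyama aldol addition in which the dienol ether reacts through its γ-carbon with the enal to give the (2E)-enoate, and the chiral bisphosphoramide is expected to override the remote C9 center and set C4 as (S).

**Step 7**
Reactants: 9
Product: 10 methyl (2E,5S,6E,8R)-5-(tert-butyldimethylsilyloxy)-10-[methoxy(methyl)amino]-3,7-dimethyl-10-oxo-8-(triethylsilyloxy)deca-2,6-dienoate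
Conditions: t-BuMe2SiOTf, 2,6-lutidine, CH2Cl2, −78 °C
Reagents that add atoms: tert-butyldimethylsilyl trifluoromethanesulfonate, CC(C)(C)[Si](C)(C)OS(=O)(=O)C(F)(F)F
Why: Silyl triflate and a hindered base silylate the secondary allylic alcohol at low temperature, and this ether is kept to the end as the stereocontrolling tether substituent and the precursor of the C4 ketone.

**Step 8**
Reactants: 10
Product: 11 (2E,5S,6E,8R)-5-(tert-butyldimethylsilyloxy)-10-[methoxy(methyl)amino]-3,7-dimethyl-10-oxo-8-(triethylsilyloxy)deca-2,6-dienoic acid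
Conditions: Me3SnOH, ClCH2CH2Cl, 70 °C; dilute aq. HCl wash
Reagents that add atoms: trimethyltin hydroxide, C[Sn](C)(C)O
Why: Trimethyltin hydroxide effects a mild saponification of the methyl ester that should leave both silyl ethers, the N-methoxy-N-methylamide and the δ-silyloxy enoate unit untouched.

**Step 9**
Reactants: 11
Product: 14 (3R)-3-[4-(tert-butyldimethylsilyloxy)-7-methyl-2-methylidene-6-oxobicyclo[3.1.1]heptan-7-yl]-N-methoxy-N-methyl-3-(triethylsilyloxy)propanamide (silyloxy trans to the C7 bridge; 7-methyl syn to the C2–C4 bridge), via acid chloride 12 (not isolated), via vinylketene 13 (not isolated)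
Conditions: 1-chloro-N,N,2-trimethylprop-1-en-1-amine, CH2Cl2, 0 °C to rt; then slow addition to Et3N, PhMe (high dilution), reflux
Reagents that add atoms: none
Why: Dehydrochlorination at the C6 methyl group gives the vinylketene, whose intramolecular thermal ketene–alkene [2+2] cycloaddition joins the carbonyl carbon C2 to the less substituted alkene carbon C3 and C7 to C8 (the bicyclo[3.1.1] mode known for geranic-type acid chlorides), suprafacial addition to the E-alkene placing the C8 methyl syn to the C4–C6 bridge and the C4 silyloxy group in the tether avoiding that methyl so that C3, C7 and C8 arise in one enantiomeric series.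

**Step 10**
Reactants: 14; 15 trimethyl phosphonoacetate
Product: 16 methyl 2-[4-(tert-butyldimethylsilyloxy)-7-[(1R)-3-[methoxy(methyl)amino]-3-oxo-1-(triethylsilyloxy)propyl]-7-methyl-2-methylidenebicyclo[3.1.1]heptan-6-ylidene]acetate (both alkene isomers; ring configuration as in 14)
Conditions: NaH, THF, 0 °C to reflux
Reagents that add atoms: none
Why: Horner–Wadsworth–Emmons olefination of the strained cyclobutanone, which cannot enolize because both α-carbons are bridgeheads, installs C1 and C15 as an alkylidene acetate whose double bond geometry is of no consequence.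

**Step 11**
Reactants: 16; 17 dimethyl(methylidene)ammonium iodide
Product: 19 methyl 2-[4-(tert-butyldimethylsilyloxy)-7-[(1R)-3-[methoxy(methyl)amino]-3-oxo-1-(triethylsilyloxy)propyl]-7-methyl-2-methylidenebicyclo[3.1.1]heptan-6-yl]-3-(dimethylamino)propanoate (6-H on the face of the C2–C4 bridge; epimers at the ester α-carbon), via silyl ketene acetal 18 (not isolated)
Conditions: [(Ph3P)CuH]6 (cat.), 1,2-(Ph2P)2C6H4 (cat.), PhMe2SiH, PhMe, rt; then 17, CH2Cl2, rt; aq. NaHCO3
Reagents that add atoms: none
Why: Copper hydride-catalyzed 1,4-hydrosilylation is chemoselective for the enoate and should deliver hydride to C2 from the face turned away from the C9 side chain, which sets C2 with C1 pseudo-axial toward C9, and the silyl ketene acetal is then trapped at C1 by the iminium salt in a Mannich reaction (the C1 configuration is irrelevant).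

**Step 12**
Reactants: 19
Product: 21 methyl 2-[4-(tert-butyldimethylsilyloxy)-7-[(1R)-3-[methoxy(methyl)amino]-3-oxo-1-(triethylsilyloxy)propyl]-7-methyl-2-methylidenebicyclo[3.1.1]heptan-6-yl]prop-2-enoate (ring configuration as in 19), via trimethylammonium iodide 20 (not isolated)
Conditions: MeI, MeOH, rt; then DBU, CH2Cl2, rt
Reagents that add atoms: none
Why: Exhaustive N-methylation followed by base-induced β-elimination of trimethylamine (Hofmann-type elimination of a Mannich base) gives the α-methylene ester without forming an enolate that could attack the amide.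

**Step 13**
Reactants: 21
Product: 23 bridged α-methylene lactone (O9–C15 lactone between the C9 hydroxyl and the acrylate on C2: a 5-methylidene-3-oxabicyclo[4.1.1]octan-4-one unit across the C2/C8 diagonal; C4 silyloxy; C6 methylidene and C11 N-methoxy-N-methylamide retained), via hydroxy ester 22 (not isolated)
Conditions: PPTS, MeOH, 0 °C; then ClBu2SnOSnBu2Cl (cat.), PhMe, reflux
Reagents that add atoms: none
Why: Acid-catalyzed methanolysis removes the triethylsilyl ether selectively, and tin-catalyzed intramolecular transesterification should then close the seven-membered lactone because C1 and C9 are held face to face on the cyclobutane diagonal.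

**Step 14**
Reactants: 23
Product: 26 cage keto lactone (C1 quaternary: CH3; lactone carbonyl C15 to O9; ketone C11 to C10; the six-membered keto lactone ring C1–C15–O9–C9–C10–C11 spans the C2/C8 diagonal as a 6-oxabicyclo[3.2.2]nonane-7,9-dione unit; C4 silyloxy and C6 methylidene retained), via lithium lactone enolate 24 (not isolated), via lithium hemiaminal alkoxide 25 (not isolated)
Conditions: LiBH(s-Bu)3 (1.1 equiv), THF, −78 to −20 °C; aq. NH4Cl
Reagents that add atoms: none
Why: Proposed new method: the bulky borohydride adds hydride 1,4 to the unhindered exocyclic methylene of the α-methylene lactone, which creates the C1 methyl group and, regiospecifically and without base, the lithium lactone enolate 24; C1 of this enolate then attacks the C11 N-methoxy-N-methylamide carbonyl to give the chelated hemiaminal alkoxide 25, which releases the ketone only on quench, so that neither retro-Claisen cleavage nor β-elimination of the O9 carboxylate should follow. The closest known reaction types are the trialkylborohydride-triggered reductive aldol cyclization and the acylation of ester enolates by N-methoxy-N-methylamides, merged here into a reductive Dieckmann-type closure. The new C1–C11 bond closes the seven-membered carbocycle in a 7-(enolexo)-exo-trig mode and at the same time a six-membered lactone-containing ring in a 6-(enolendo)-exo-trig mode. The only new stereocenter, quaternary C1, is fixed by the temporary lactone: C15 is held on the side of O9, so the C10–C11 arm of C9 can reach only the opposite lobe of the enolate and the methyl group ends up exo, which is the target configuration. The step needs 1,4- over 1,2-hydride delivery and C-acylation over proton transfer from C10; the unsubstituted acrylate terminus with the hindered hydride should secure the first, and the proximity of C1 and C11 enforced by the pseudo-axial C2/C8 substituents of the cyclobutane the second.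

**Step 15**
Reactants: 26
Product: 27 triol (target skeleton with C15H2OH; C9–OH; C11–OH trans to C15 and anti to C9–OH; C4–OSi(t-Bu)Me2; C6 exocyclic methylidene)
Conditions: LiAlH4, THF, −78 to 0 °C; aq. NaOH work-up
Reagents that add atoms: none
Why: Hydride reduction in which the C11 ketone should be attacked from the open underside of the cage next to the lactone bridge, away from the cyclobutane bridge (the same face to which O9/O15 aluminates would deliver hydride after lactone opening), which sets C11–OH trans to C15, and the lactone is reduced to the C9/C15 diol, removing the tether.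

**Step 16**
Reactants: 27; 28 angelic acid [(Z)-2-methylbut-2-enoic acid]
Product: 29 C15 mono-angelate (O15 (Z)-2-methylbut-2-enoate of 27; C9–OH and C11–OH free; C4–OSi(t-Bu)Me2 and C6 methylidene retained)
Conditions: 28 (1.05 equiv), 2,4,6-Cl3C6H2COCl, Et3N, PhMe, rt; then 27, PhMe, rt to 40 °C
Reagents that add atoms: none
Why: Yamaguchi-type esterification with one equivalent of the preformed mixed anhydride and no nucleophilic catalyst should acylate the primary C15 hydroxyl in preference to the two secondary hydroxyls, each of which sits next to a quaternary carbon, under the conditions in which (Z)-2-methylbut-2-enoates are least prone to isomerize to tiglates.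

**Step 17**
Reactants: 29; 28 angelic acid
Product: 30 C9,C15 bis-angelate (O9 and O15 (Z)-2-methylbut-2-enoates of 27; C11–OH free; C4–OSi(t-Bu)Me2 and C6 methylidene retained)
Conditions: 28 (1.05 equiv), 2,4,6-Cl3C6H2COCl, Et3N, PhMe, rt; then 29, PhMe, 60 °C
Reagents that add atoms: none
Why: A second Yamaguchi-type esterification with one equivalent of mixed anhydride should take place at C9–OH, whose neighbour C8 is a cyclobutane carbon with its substituents tied back, rather than at C11–OH, which is flanked by the quaternary C1 carrying the methyl group and the acyloxymethyl arm.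

**Step 18**
Reactants: 30; 28 angelic acid
Product: 31 tris-angelate (O9; O11 and O15 (Z)-2-methylbut-2-enoates of 27; C4–OSi(t-Bu)Me2 and C6 methylidene retained)
Conditions: 28 (excess), 2,4,6-Cl3C6H2COCl, Et3N, PhMe, rt; then 30, PhMe, 80 °C
Reagents that add atoms: none
Why: The same mixed anhydride esterification at higher temperature acylates the last and most hindered hydroxyl at C11, again without a nucleophilic catalyst so that the Z geometry of all three esters should be kept.

**Step 19**
Reactants: 31
Product: 32 C4 alcohol (tris-angelate with free C4–OH on the face toward C2 and C6 methylidene)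
Conditions: HF·pyridine, pyridine, THF, 0 °C to rt
Reagents that add atoms: none
Why: Buffered fluoride desilylation cleaves the remaining silyl ether and should leave the three angelates and both alkenes untouched.

**Step 20**
Reactants: 32
Product: 34 CNP0266467.1 (target), via β,γ-unsaturated ketone 33 (not isolated)
Conditions: 1,1,1-triacetoxy-1,1-dihydro-1,2-benziodoxol-3(1H)-one (DMP), CH2Cl2, rt; aq. wash; then DBU (cat.), CH2Cl2, 0 °C
Reagents that add atoms: none
Why: Periodinane oxidation of the secondary alcohol gives the β,γ-unsaturated ketone, and base-catalyzed isomerization moves the exocyclic double bond into conjugation (C3 is a bridgehead, so only C5 can be deprotonated), which gives the C4(=O)–C5=C6(CH3) enone and removes the C4 stereocenter.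

**Compound list**

1 | (E)-4,4-dimethoxy-2-methylbut-2-enal | COC(OC)/C=C(\C)C=O | starting material
2 | (R)-2-hydroxy-1,2,2-triphenylethyl acetate | CC(=O)O[C@H](c1ccccc1)C(O)(c1ccccc1)c1ccccc1 | starting material
3 | (R)-2-hydroxy-1,2,2-triphenylethyl (3R,4E)-3-hydroxy-6,6-dimethoxy-4-methylhex-4-enoate | COC(OC)/C=C(\C)[C@H](O)CC(=O)O[C@H](c1ccccc1)C(O)(c1ccccc1)c1ccccc1 | intermediate
4 | (3R,4E)-3-hydroxy-N,6,6-trimethoxy-N,4-dimethylhex-4-enamide | COC(OC)/C=C(\C)[C@H](O)CC(=O)N(C)OC | intermediate
5 | (3R,4E)-N,6,6-trimethoxy-N,4-dimethyl-3-(triethylsilyloxy)hex-4-enamide | COC(OC)/C=C(\C)[C@H](O[Si](CC)(CC)CC)CC(=O)N(C)OC | intermediate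
6 | (3R,4E)-N-methoxy-N,4-dimethyl-6-oxo-3-(triethylsilyloxy)hex-4-enamide | O=C/C=C(\C)[C@H](O[Si](CC)(CC)CC)CC(=O)N(C)OC | intermediate
7 | methyl 3-methylbut-2-enoate | COC(=O)C=C(C)C | starting material
8 | tert-butyl[(1-methoxy-3-methylbuta-1,3-dien-1-yl)oxy]dimethylsilane | COC(O[Si](C)(C)C(C)(C)C)=CC(C)=C | intermediate
9 | methyl (2E,5S,6E,8R)-5-hydroxy-10-[methoxy(methyl)amino]-3,7-dimethyl-10-oxo-8-(triethylsilyloxy)deca-2,6-dienoate | COC(=O)/C=C(\C)C[C@H](O)/C=C(\C)[C@H](O[Si](CC)(CC)CC)CC(=O)N(C)OC | intermediate
10 | methyl (2E,5S,6E,8R)-5-(tert-butyldimethylsilyloxy)-10-[methoxy(methyl)amino]-3,7-dimethyl-10-oxo-8-(triethylsilyloxy)deca-2,6-dienoate | COC(=O)/C=C(\C)C[C@H](O[Si](C)(C)C(C)(C)C)/C=C(\C)[C@H](O[Si](CC)(CC)CC)CC(=O)N(C)OC | intermediate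
11 | (2E,5S,6E,8R)-5-(tert-butyldimethylsilyloxy)-10-[methoxy(methyl)amino]-3,7-dimethyl-10-oxo-8-(triethylsilyloxy)deca-2,6-dienoic acid | OC(=O)/C=C(\C)C[C@H](O[Si](C)(C)C(C)(C)C)/C=C(\C)[C@H](O[Si](CC)(CC)CC)CC(=O)N(C)OC | intermediate
12 | acid chloride of 11 | ClC(=O)/C=C(\C)C[C@H](O[Si](C)(C)C(C)(C)C)/C=C(\C)[C@H](O[Si](CC)(CC)CC)CC(=O)N(C)OC | intermediate
13 | vinylketene: (5S,6E,8R)-5-(tert-butyldimethylsilyloxy)-10-[methoxy(methyl)amino]-7-methyl-3-methylidene-8-(triethylsilyloxy)deca-1,6-diene-1,10-dione | O=C=CC(=C)C[C@H](O[Si](C)(C)C(C)(C)C)/C=C(\C)[C@H](O[Si](CC)(CC)CC)CC(=O)N(C)OC | intermediate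
14 | (3R)-3-[4-(tert-butyldimethylsilyloxy)-7-methyl-2-methylidene-6-oxobicyclo[3.1.1]heptan-7-yl]-N-methoxy-N-methyl-3-(triethylsilyloxy)propanamide (silyloxy trans to the C7 bridge; 7-methyl syn to the C2–C4 bridge) | O=C1[C@H]2[C@@H](O[Si](C)(C)C(C)(C)C)CC(=C)[C@@H]1[C@@]2(C)[C@H](O[Si](CC)(CC)CC)CC(=O)N(C)OC | intermediate
15 | trimethyl phosphonoacetate | COC(=O)CP(=O)(OC)OC | starting material
16 | methyl 2-[bicyclo[3.1.1]heptan-6-ylidene]acetate derived from 14 (both alkene isomers) | COC(=O)C=C1[C@H]2[C@@H](O[Si](C)(C)C(C)(C)C)CC(=C)[C@@H]1[C@@]2(C)[C@H](O[Si](CC)(CC)CC)CC(=O)N(C)OC | intermediate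
17 | dimethyl(methylidene)ammonium iodide | C=[N+](C)C.[I-] | starting material
18 | dimethyl(phenyl)silyl methyl ketene acetal of the reduced ester | COC(O[Si](C)(C)c3ccccc3)=C[C@@H]1[C@H]2[C@@H](O[Si](C)(C)C(C)(C)C)CC(=C)[C@@H]1[C@@]2(C)[C@H](O[Si](CC)(CC)CC)CC(=O)N(C)OC | intermediate
19 | methyl 3-(dimethylamino)-2-[bicyclo[3.1.1]heptan-6-yl]propanoate (Mannich base; epimers at the ester α-carbon) | COC(=O)C(CN(C)C)[C@@H]1[C@H]2[C@@H](O[Si](C)(C)C(C)(C)C)CC(=C)[C@@H]1[C@@]2(C)[C@H](O[Si](CC)(CC)CC)CC(=O)N(C)OC | intermediate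
20 | trimethylammonium iodide of 19 | COC(=O)C(C[N+](C)(C)C)[C@@H]1[C@H]2[C@@H](O[Si](C)(C)C(C)(C)C)CC(=C)[C@@H]1[C@@]2(C)[C@H](O[Si](CC)(CC)CC)CC(=O)N(C)OC.[I-] | intermediate
21 | methyl 2-[bicyclo[3.1.1]heptan-6-yl]prop-2-enoate (α-methylene ester) | COC(=O)C(=C)[C@@H]1[C@H]2[C@@H](O[Si](C)(C)C(C)(C)C)CC(=C)[C@@H]1[C@@]2(C)[C@H](O[Si](CC)(CC)CC)CC(=O)N(C)OC | intermediate
22 | hydroxy ester (21 without the triethylsilyl group) | COC(=O)C(=C)[C@@H]1[C@H]2[C@@H](O[Si](C)(C)C(C)(C)C)CC(=C)[C@@H]1[C@@]2(C)[C@H](O)CC(=O)N(C)OC | intermediate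
23 | bridged α-methylene lactone (O9–C15) | C=C1[C@@H]2[C@H]3[C@@H](O[Si](C)(C)C(C)(C)C)CC(=C)[C@@H]2[C@@]3(C)[C@@H](CC(=O)N(C)OC)OC1=O | intermediate
24 | lithium lactone enolate | [Li+].CC=1[C@@H]2[C@H]3[C@@H](O[Si](C)(C)C(C)(C)C)CC(=C)[C@@H]2[C@@]3(C)[C@@H](CC(=O)N(C)OC)OC=1[O-] | intermediate
25 | lithium hemiaminal alkoxide | O=C5[C@]1(C)[C@@H]2[C@H]3[C@@H](O[Si](C)(C)C(C)(C)C)CC(=C)[C@@H]2[C@@]3(C)[C@H](O5)CC1([O-])N(C)OC.[Li+] | intermediate
26 | cage keto lactone | O=C5[C@]1(C)[C@@H]2[C@H]3[C@@H](O[Si](C)(C)C(C)(C)C)CC(=C)[C@@H]2[C@@]3(C)[C@H](O5)CC1=O | intermediate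
27 | triol with C4 silyl ether | OC[C@]1(C)[C@@H]2[C@H]3[C@@H](O[Si](C)(C)C(C)(C)C)CC(=C)[C@@H]2[C@@]3(C)[C@H](O)C[C@H]1O | intermediate
28 | angelic acid | C/C=C(/C)C(=O)O | starting material
29 | C15 mono-angelate with C4 silyl ether (C9–OH and C11–OH free) | C/C=C(/C)C(=O)OC[C@]1(C)[C@@H]2[C@H]3[C@@H](O[Si](C)(C)C(C)(C)C)CC(=C)[C@@H]2[C@@]3(C)[C@H](O)C[C@H]1O | intermediate
30 | C9,C15 bis-angelate with C4 silyl ether (C11–OH free) | C/C=C(/C)C(=O)OC[C@]1(C)[C@@H]2[C@H]3[C@@H](O[Si](C)(C)C(C)(C)C)CC(=C)[C@@H]2[C@@]3(C)[C@H](OC(=O)/C(C)=C\C)C[C@H]1O | intermediate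
31 | tris-angelate with C4 silyl ether | C/C=C(/C)C(=O)OC[C@]1(C)[C@@H]2[C@H]3[C@@H](O[Si](C)(C)C(C)(C)C)CC(=C)[C@@H]2[C@@]3(C)[C@H](OC(=O)/C(C)=C\C)C[C@H]1OC(=O)/C(C)=C\C | intermediate
32 | tris-angelate C4 alcohol | C/C=C(/C)C(=O)OC[C@]1(C)[C@@H]2[C@H]3[C@@H](O)CC(=C)[C@@H]2[C@@]3(C)[C@H](OC(=O)/C(C)=C\C)C[C@H]1OC(=O)/C(C)=C\C | intermediate
33 | β,γ-unsaturated ketone | C/C=C(/C)C(=O)OC[C@]1(C)[C@@H]2[C@H]3C(=O)CC(=C)[C@@H]2[C@@]3(C)[C@H](OC(=O)/C(C)=C\C)C[C@H]1OC(=O)/C(C)=C\C | intermediate
34 | CNP0266467.1 | C/C=C(/C)C(=O)OC[C@]1(C)[C@@H]2[C@H]3C(=O)C=C(C)[C@@H]2[C@@]3(C)[C@H](OC(=O)/C(C)=C\C)C[C@H]1OC(=O)/C(C)=C\C | target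

**Step count and risks**

Total step count: 20. Longest linear sequence: 19 (steps 1–4 and 6–20).

Steps most likely to fail:

Step 14 (proposed new method). The hydride could reduce the N-methoxy-N-methylamide or the lactone carbonyl directly. The enolate could also take a proton from C10, after which the O9 carboxylate would be eliminated, or C-acylation could fail for strain reasons. The fallback gives up the lactone tether and uses known chemistry, setting out from 16. Copper hydride-catalyzed conjugate reduction with protic work-up gives the saturated methyl ester F1. LiN(i-Pr)2 in THF at −78 °C deprotonates the ester, which is more acidic than the amide, and intramolecular acylation on the N-methoxy-N-methylamide (Dieckmann-type) gives the cyclic β-keto ester F2. MeI and K2CO3 in acetone should methylate C1 from the face away from the neighbouring C9 silyloxy group to give the quaternary keto ester F3. PPTS in MeOH frees the C9 alcohol to give the hydroxy ketone F4. Me4NBH(OAc)3 (Evans–Saksena hydroxyl-directed reduction) should give the anti diol F5. LiAlH4 then reduces the ester and returns to the route at 27.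

Step 13. Lactonization may lose to oxa-Michael addition of the C9 hydroxyl to the acrylate or to intermolecular transesterification. The fallback activates the acid instead of relying on ester exchange, setting out from 21. Me3SnOH gives the acrylic acid F6, HF·pyridine removes the triethylsilyl group to give the hydroxy acid F7, and mixed-anhydride lactonization (2,4,6-trichlorobenzoyl chloride, Et3N, then DMAP at high dilution) returns to the route at 23.

Step 17. Site selectivity between the two hindered secondary hydroxyls may be poor, acyl migration from O15 to O11 may scramble the esters, or Z to E isomerization to tiglate may set in if the acylation has to be forced. The fallback needs no site selectivity and builds the Z-alkenes after acylation, setting out from 29. Esterification of both secondary hydroxyls with the small 2-[bis(2,2,2-trifluoroethoxy)phosphoryl]propanoic acid (DCC, DMAP) gives the bis-phosphonopropanoate F8. Still–Gennari olefination with acetaldehyde (KN(SiMe3)2, 18-crown-6, THF, −78 °C) then forms the two remaining (Z)-2-methylbut-2-enoates and returns to the route at 31.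

**Further compounds**

F1 | step 14 | saturated methyl ester (methyl 2-[bicyclo[3.1.1]heptan-6-yl]acetate from 16) | COC(=O)C[C@@H]1[C@H]2[C@@H](O[Si](C)(C)C(C)(C)C)CC(=C)[C@@H]1[C@@]2(C)[C@H](O[Si](CC)(CC)CC)CC(=O)N(C)OC
F2 | step 14 | cyclic β-keto ester (C1–H; C11 ketone) | COC(=O)C1[C@@H]2[C@H]3[C@@H](O[Si](C)(C)C(C)(C)C)CC(=C)[C@@H]2[C@@]3(C)[C@H](O[Si](CC)(CC)CC)CC1=O
F3 | step 14 | quaternary keto ester (C1 methylated) | COC(=O)[C@]1(C)[C@@H]2[C@H]3[C@@H](O[Si](C)(C)C(C)(C)C)CC(=C)[C@@H]2[C@@]3(C)[C@H](O[Si](CC)(CC)CC)CC1=O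
F4 | step 14 | hydroxy ketone (C9–OH free) | COC(=O)[C@]1(C)[C@@H]2[C@H]3[C@@H](O[Si](C)(C)C(C)(C)C)CC(=C)[C@@H]2[C@@]3(C)[C@H](O)CC1=O
F5 | step 14 | anti diol ester | COC(=O)[C@]1(C)[C@@H]2[C@H]3[C@@H](O[Si](C)(C)C(C)(C)C)CC(=C)[C@@H]2[C@@]3(C)[C@H](O)C[C@H]1O
F6 | step 13 | acrylic acid (acid of 21) | OC(=O)C(=C)[C@@H]1[C@H]2[C@@H](O[Si](C)(C)C(C)(C)C)CC(=C)[C@@H]1[C@@]2(C)[C@H](O[Si](CC)(CC)CC)CC(=O)N(C)OC
F7 | step 13 | hydroxy acid | OC(=O)C(=C)[C@@H]1[C@H]2[C@@H](O[Si](C)(C)C(C)(C)C)CC(=C)[C@@H]1[C@@]2(C)[C@H](O)CC(=O)N(C)OC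
F8 | step 17 | C9,C11 bis-phosphonopropanoate of 29 (C15 angelate retained) | C/C=C(/C)C(=O)OC[C@]1(C)[C@@H]2[C@H]3[C@@H](O[Si](C)(C)C(C)(C)C)CC(=C)[C@@H]2[C@@]3(C)[C@H](OC(=O)C(C)P(=O)(OCC(F)(F)F)OCC(F)(F)F)C[C@H]1OC(=O)C(C)P(=O)(OCC(F)(F)F)OCC(F)(F)F
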